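The numbers are made up; the result is computed.

**The flask.** Within 30 s, X should end as X.Q, dissolved or as crystals E, while Q can carry X.Q on to Q.X.Q.

X 0.050 M; L 1.05 equiv; time 30 s; volume of the second phase over the first 0.25

    Q ⇌ L, rate k1*([Q] - [L]/K1) per volume of the first phase (K1 = 0.607, k1 = 1.55 s⁻¹)
    X + Q → X.Q (k2 = 15.8 M⁻¹ s⁻¹)
    Q + X.Q → Q.X.Q (k3 = 15.1 M⁻¹ s⁻¹)
    E ⇌ X.Q, rate k4*(cs4 - [X.Q]) while solid is left; crystals form when [X.Q] > cs4 (cs4 = 1.2 mM, k4 = 0.226 s⁻¹)
    Q → Z (k5 = 0.0299 s⁻¹)

- amount of X.Q and E together at 30 s, in percent of the X charged
- the change that raises the amount of X.Q and E together at 30 s, in percent of the X charged most ("none" if none brings more than 2 percentage points) (violet / ochre / teal / amber / none)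
- amount of X.Q and E together at 30 s, in percent of the X charged, after teal

- violet: doubling the amount of L, all else as stated
- ochre: doubling the solubility in step 4, all else as stated
- teal: doubling the transfer coefficient of step 1, all else as stated
- amber: doubling the dissolution coefficient of step 4, all else as stated

**The crossing.** With [X.Q] far above the solubility 1.2 mM, a dissolved X.Q passes to Q.X.Q at k3[Q] and into crystals at about k4. The two ways are equal at [Q] = k4/k3 = 0.0150 M, the crossing [Q], where this selectivity factor is one. L equilibrates within 0.0850 s, faster than the 0.88 s half-life of Q, so teal should change little. [Q] therefore starts near 0.0456 M, or 3.04 times the crossing.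

**Above it.** Subtracting the Q and L still held at the crossing leaves 70.5% of the X charge as Q spent above it. Take k2 close to k3 and set crystals aside. Then Q spent is about u minus u cubed over 6, with u = k2∫[Q]dt, which gives u = 0.764. That leaves X 46.6%, X.Q 35.6% and Q.X.Q 17.8%.

**First number.** Z takes about k5/(k2[X]) = 3.78% of the X charge. If over-reaction stopped at the crossing, the balance X.Q + 2 Q.X.Q = Q charge − Z would give 65.6%.

**Weak link.** It does not stop there. Past the crossing, [Q] falls at λ = 0.553 s⁻¹, so a dissolved X.Q still over-reacts with probability k4/(k4+λ) = 29.0%. Q.X.Q rises to 28.1% and the yield falls to 44.9%, the number committed to here, teal included. Amber lifts the crossing to 0.0300 M, towards the starting [Q], so amber is the choice.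

**The forecast.** It gave 45.5% (from 42% to 49%), 45.5% after teal, and amber, since “faster crystallisation protects it from over-reaction”.

**The result.** The flask gives 46.6%, 46.6% after teal, and amber as best, at 6.9 percentage points.

**Next flask.** In this flask [Q] is 0.00849 M at 3.00 s, below the crossing, and Q.X.Q already stands at 20.4%. The neighbouring flask holds 0.20 M of X with the same crossing, so its starting [Q] reckons to 12.2 times the crossing. The same reckoning spends 96.4% of the X charge above it, so u = 1.11. For the neighbouring flask the reckoning then puts Q.X.Q at 34.5% and the yield at 35.0%. The simulated neighbouring flask ends at 40.0% of X.Q and E together, with Q.X.Q at 31.9%.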